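## The problem

The carbon skeleton of target 13 is that of benzyl alcohol: one six-membered carbocycle with a single exocyclic carbon (C7), so the task lies in the oxidation pattern and its stereochemistry, not in C–C bond construction. With the ring numbered C1 (quaternary, bearing C7), C2 (free hydroxyl), C3 (benzoate), C4=C5 and C6, two adjacent ring bonds carry oxygen: C1–C6 as a cis-fused oxirane and C2–C3 as a cis diol, while C4=C5 must stay an alkene. The four stereocentres C1, C2, C3 and C6 are contiguous, and the C2 and C3 oxygens stand on the face opposite to the epoxide oxygen, the face of the C7 methylene. An epoxide already in place can therefore steer a cis-dihydroxylation to its far side, but the absolute configuration must come from outside. The functional groups are fragile: the oxirane is allylic at C6 and tertiary at C1 and opens with acids, Lewis acids and soft nucleophiles; the allylic C3 benzoate can migrate to the cis C2 hydroxyl under base; and the C2 and C3 hydroxyls must be told apart in the last acylation. The feature that invites a short route appears when the C2 and C3 oxygens are removed in thought: the C1–C6 oxirane flanking the diene C2=C3–C4=C5 is the 1,2-oxide of benzyl alcohol (9). Such an arene oxide interconverts with its oxepin valence tautomer by electrocyclic opening and closure, so C1 and C6 racemise continuously, and its C7 hydroxyl sits on the face anti to the epoxide oxygen within hydrogen-bonding reach of C2=C3. A chiral oxidant delivered by that hydroxyl could thus set all four stereocentres in one operation from a racemic precursor.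

## Retrosynthesis

**13 to triol 11 and benzoyl chloride 12.** The two acyl C–O bonds at O7 and O3 are cut last. Neither benzoate can be carried earlier: the C3 oxygen does not exist before the key step, and the C7 hydroxyl must be free there to act as a hydrogen-bond donor. Triol 11 already holds all four stereocentres. The forward step must acylate the primary hydroxyl and the allylic C3 hydroxyl but not the C2 hydroxyl, which is shielded by the quaternary C1.

**11 to arene oxide 9 (through osmate ester 10).** The C2–O and C3–O bonds are cut together. The neighbouring cut, the two epoxide C–O bonds, would lead back to the cis-dihydrodiol of a benzyl alcohol derivative, which has no short chemical synthesis. Cutting ring C–C bonds would mean building a six-membered ring that benzene chemistry supplies for nothing. The chosen cut removes every fixed stereocentre at once, because 9 racemises through oxepin-2-ylmethanol. The forward reaction must react through the oxide tautomer, choose C2=C3 over C4=C5, add anti to the epoxide oxygen and select one of the two interconverting enantiomers. The first three tasks are given to a hydrogen bond between the C7 hydroxyl and an OsO4–diamine complex, the last to the chirality of the diamine. Low temperature (which raises the share of the oxide tautomer), a non-coordinating solvent and a preformed chelate complex are the measures taken to keep the hydrogen bond in control.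

**9 to dibromo epoxy alcohol 6 (through silyl ethers 7 and 8).** The two ring double bonds are traced back to two C–Br/C–H pairs: C2=C3 and C4=C5 arise by twofold loss of HBr from the 3,4-dibromide. This is the classical entry to benzene oxides and needs only base, which arene oxides tolerate. Compound 6 is a stable, saturated epoxide. The forward step must keep the C7 hydroxyl from displacing a bromide intramolecularly, which is why it is silylated in the flask (7), carried through the elimination (8) and released again.

**6 to allylic alcohol 5.** The two oxirane C–O bonds are cut. Alcohol 5 has only one alkene, so no chemoselectivity is asked, and facial selectivity is irrelevant because the bromine-bearing centres vanish later.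

**5 to ester 4.** The C7 oxidation level is adjusted: the alcohol comes from the ester by hydride reduction. The ester is kept up to this point because it activates the dienophile in the first step and deactivates the C1=C6 alkene towards bromine in the second.

**4 to diene ester 3.** The C3–Br and C4–Br bonds are cut. Bromination at the ester stage, rather than after reduction and epoxidation, discriminates between the two alkenes electronically and avoids bromoetherification by a free hydroxyl.

**3 to buta-1,3-diene 1 and methyl propiolate 2.** The C1–C2 and C5–C6 ring bonds are cut in a Diels–Alder sense. The 1,4-diene places one alkene where the epoxide is needed and the other where the dibromide is needed; a Birch-type 2,5-diene would not.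

## Roads not taken

**Alternative 1:** chromium-mediated ring closure at C5–C6. The cut is the C5–C6 ring bond. In the forward direction CrCl2 with catalytic NiCl2 would turn the Z-iodoalkene of acyclic aldehyde A1 into a vinylchromium reagent that adds to the C6 aldehyde (Nozaki–Hiyama–Kishi cyclisation) to give cyclohexenol A2. Its new C6 hydroxyl must stand trans to the C1 silyloxy group so that sulfonylation, removal of the triethylsilyl group and intramolecular displacement can close the epoxide.
- Merits: the reaction is reliable for six-membered rings and tolerant of esters, and C1, C2 and C3 would be fixed beforehand in an open chain by established asymmetric methods, so the absolute configuration would be secure.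
- Weak points: A1 is itself a demanding target (a fully substituted carbinol next to an aldehyde, three differentiated oxygens, a Z-iodoalkene). The C6 configuration rests on modest 1,2-induction. After ring closure at least four further steps are needed, during which a C3 benzoate sits beside a C2 oxygen being unmasked and acyl migration threatens.
- Comparison: this road is better in certainty of configuration and uses only known reaction types. The chosen plan sets against it seven steps, no lasting protecting group and four stereocentres fixed in one operation, at the price of an untested key step.

**Alternative 2:** furan–vinylene carbonate cycloaddition. The cut is C1–C2 and C3–C4. Furfuryl benzoate A3 and vinylene carbonate A4 would combine in an endo [4+2] cycloaddition to give 7-oxanorbornene A5, in which the cis diol (as carbonate) and the C1 oxygen are installed together, with the carbonate anti to the oxygen bridge as the target requires.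
- Merits: cheap achiral materials, a guaranteed cis diol, and known reaction types throughout.
- Weak points: furan cycloadditions are reversible and give endo/exo mixtures, and A5 is racemic, so a resolution or an asymmetric variant must be added. The oxygen bridge C1–O–C4 must then become the C1–O–C6 oxirane with the alkene moved to C4=C5, which requires cleaving the C4–O bond and re-closing the C1 alkoxide on an activated C6 over several steps. The carbonate must finally be opened to a C3 benzoate and a free C2 hydroxyl.
- Comparison: in precedent this road is stronger than the chosen plan. The chosen plan sets against it built-in enantiocontrol, no bridge relocation and about half the length.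

**Alternative 3:** lactone-enolate Claisen ring contraction. The cut is C1–C6. O-Silylation of the enolate of pentose-derived lactone A6 and Ireland–Claisen rearrangement through a boat would form C1–C6, break the lactone C4–O bond, create C4=C5 and deliver cyclohexene acid A7, with a C6 chloride trans to the C1 oxygen ready for epoxide closure.
- Merits: absolute configuration from the chiral pool, the cis diol pre-installed as an acetonide, and the quaternary C1 made stereospecifically.
- Weak points: A6 needs a long preparation, including an E-chlorovinyl group. A7 carries a carboxylic acid that must be reduced to C7 in the presence of an allylic chloride. The acetonide must be removed by acid either before epoxide closure (freeing three hydroxyls next to a leaving group) or after it (endangering the vinyl epoxide). The C2/C3 differentiation remains as in the chosen plan.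
- Comparison: this road is better in stereochemical certainty and equal in the final acylation problem. The chosen plan sets against it step economy and freedom from protecting-group and oxidation-state changes.

Key step: step 6

## Route

Assumption: which enantiomer of the diamine selects the (1S,6S)-oxide cannot be deduced from precedent; the (1R,2R)-diamine is written, and its antipode would be used if the sense proved opposite.

Step 1
Reactants: 1 buta-1,3-diene, 2 methyl propiolate
Product: 3 methyl cyclohexa-1,4-diene-1-carboxylate
Conditions: toluene, hydroquinone (cat.), sealed tube, 110 °C
Reagents that add atoms: none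
Why: Thermal Diels–Alder [4+2] cycloaddition of the s-cis diene with the electron-poor alkyne gives the 1,4-diene directly; no regio- or stereochemical question arises and the inhibitor suppresses diene polymerisation.

Step 2
Reactants: 3 methyl cyclohexa-1,4-diene-1-carboxylate
Product: 4 methyl trans-4,5-dibromocyclohex-1-ene-1-carboxylate (racemic)
Conditions: Br2 (1.0 equiv), CH2Cl2, −78 °C
Reagents that add atoms: bromine, BrBr
Why: Electrophilic anti addition of bromine takes the isolated, electron-richer alkene and spares the ester-deactivated one; the racemic trans configuration is immaterial because both C–Br bonds are eliminated in step 5.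

Step 3
Reactants: 4 methyl trans-4,5-dibromocyclohex-1-ene-1-carboxylate
Product: 5 (trans-4,5-dibromocyclohex-1-en-1-yl)methanol (racemic)
Conditions: iBu2AlH (2.2 equiv), CH2Cl2, −78 °C; aq. potassium sodium tartrate
Reagents that add atoms: none
Why: 1,2-Reduction of the conjugated ester by the aluminium hydride gives the allylic alcohol; secondary alkyl bromides are inert to iBu2AlH at this temperature.

Step 4
Reactants: 5 (trans-4,5-dibromocyclohex-1-en-1-yl)methanol
Product: 6 (3,4-trans-dibromo-7-oxabicyclo[4.1.0]heptan-1-yl)methanol (racemic; both epoxide diastereomers)
Conditions: VO(acac)2 (2 mol %), tBuOOH, CH2Cl2, 0 °C to rt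
Reagents that add atoms: tert-butyl hydroperoxide, CC(C)(C)OO
Why: Hydroxyl-directed vanadium-catalysed epoxidation of the allylic alcohol under neutral conditions; the oxirane forms on either ring face and both diastereomers are carried on because the bromine-bearing centres disappear in step 5.

Step 5
Reactants: 6 (3,4-trans-dibromo-7-oxabicyclo[4.1.0]heptan-1-yl)methanol
Product: 9 rac-(7-oxabicyclo[4.1.0]hepta-2,4-dien-1-yl)methanol, via dibromo epoxide trimethylsilyl ether 7 (not isolated), via arene oxide trimethylsilyl ether 8 (not isolated)
Conditions: Me3SiCl (1.1 equiv), DBU (4.5 equiv), THF, 0 to 40 °C; then K2CO3 (cat.), MeOH, 0 °C; filtration through basic alumina, kept cold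
Reagents that add atoms: none
Why: In situ silylation keeps the hydroxyl from displacing a bromide (Williamson-type bridged ether) or entering a Payne rearrangement; two anti E2 eliminations (C3–Br with C2–H, C4–Br with C5–H) then give the diene as in the classical dehydrobromination route to benzene oxides, and base-mediated methanolysis frees the primary alcohol under conditions in which arene oxides do not aromatise. Both diastereomers of 6 converge, and 9 is racemic and in equilibrium with oxepin-2-ylmethanol.

Step 6
Reactants: 9 rac-(7-oxabicyclo[4.1.0]hepta-2,4-dien-1-yl)methanol
Product: 11 (1R,2S,3S,6S)-1-(hydroxymethyl)-7-oxabicyclo[4.1.0]hept-4-ene-2,3-diol, via osmate ester diamine chelate 10 (not isolated)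
Conditions: OsO4 (1.05 equiv), (1R,2R)-N,N,N′,N′-tetramethylcyclohexane-1,2-diamine (1.1 equiv), CH2Cl2, −78 °C, 9 added slowly; then aq. Na2SO3, THF, rt
Reagents that add atoms: osmium tetroxide, O=[Os](=O)(=O)=O
Why: Proposed new method: OsO4 chelated by the diamine has electron-rich oxo ligands that accept a hydrogen bond from the C7 hydroxyl of the oxide tautomer, and it is expected to add across C2=C3 by a concerted suprafacial [3+2] cycloaddition; the closest known reaction types are OsO4–TMEDA dihydroxylations directed by allylic and homoallylic alcohols and the anti-selective cycloadditions that benzene oxides undergo through the oxide tautomer. No ring of the product is closed; only the transient five-membered osmate ester ring of 10 forms, which fixes the C2 and C3 oxygens cis to each other. Both oxygens should arrive on the face anti to the epoxide oxygen, because the C7 hydroxyl stands on that face and the usual preference of OsO4 to add anti to an allylic C–O bond points the same way; this sets C2 and C3 relative to C1 and C6. C1 and C6 are not created but selected: the oxide enantiomers interconvert through the oxepin by 6π electrocyclic opening and closure much faster than osmylation at −78 °C, so under Curtin–Hammett conditions the chiral diamine can pass the whole racemate through the enantiomer with the lower diastereomeric transition state (dynamic kinetic resolution). Three selectivities are needed: oxide over oxepin, C2=C3 over C4=C5, and one enantiomer over the other. The first is helped by low temperature, since for the parent system the oxide is the enthalpically favoured tautomer, and by the bulk of the chelate, which should be slow at the trisubstituted enol ether alkene of the oxepin; the second rests on the short hydrogen-bonded path from C7–OH to C2=C3, kept intact by the non-coordinating solvent; the third rests on the diamine. Sulfite then reduces and hydrolyses the hexavalent osmium ester without acid, so the vinyl epoxide should survive.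

Step 7
Reactants: 11 (1R,2S,3S,6S)-1-(hydroxymethyl)-7-oxabicyclo[4.1.0]hept-4-ene-2,3-diol, 12 benzoyl chloride (2.1 equiv)
Product: 13 [(1R,2S,3S,6S)-3-(benzoyloxy)-2-hydroxy-7-oxabicyclo[4.1.0]hept-4-en-1-yl]methyl benzoate
Conditions: pyridine, CH2Cl2, −30 to 0 °C
Reagents that add atoms: none
Why: Nucleophilic acyl substitution in order of steric accessibility: the primary C7 hydroxyl first, then the allylic C3 hydroxyl flanked by CH carbons in preference to the C2 hydroxyl next to the quaternary C1; a 1,2-acyl shift across the cis diol would also favour the less hindered C3 ester, and no stereocentre is touched.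

## Compound list

1 | buta-1,3-diene | C=CC=C | starting material
2 | methyl propiolate | C#CC(=O)OC | starting material
3 | methyl cyclohexa-1,4-diene-1-carboxylate | COC(=O)C1=CCC=CC1 | intermediate
4 | methyl trans-4,5-dibromocyclohex-1-ene-1-carboxylate (racemic, one enantiomer drawn) | COC(=O)C1=CC[C@@H](Br)[C@H](Br)C1 | intermediate
5 | (trans-4,5-dibromocyclohex-1-en-1-yl)methanol (racemic, one enantiomer drawn) | OCC1=CC[C@@H](Br)[C@H](Br)C1 | intermediate
6 | (3,4-trans-dibromo-7-oxabicyclo[4.1.0]heptan-1-yl)methanol (racemic, both epoxide diastereomers, epoxide centres left open in the SMILES) | OCC12C[C@@H](Br)[C@H](Br)CC1O2 | intermediate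
7 | [(3,4-trans-dibromo-7-oxabicyclo[4.1.0]heptan-1-yl)methoxy]trimethylsilane (not isolated) | C[Si](C)(C)OCC12C[C@@H](Br)[C@H](Br)CC1O2 | intermediate
8 | trimethyl[(7-oxabicyclo[4.1.0]hepta-2,4-dien-1-yl)methoxy]silane (racemic, interconverting with its oxepin; not isolated) | C[Si](C)(C)OCC12OC1C=CC=C2 | intermediate
9 | rac-(7-oxabicyclo[4.1.0]hepta-2,4-dien-1-yl)methanol, the 1,2-oxide of benzyl alcohol, in equilibrium with oxepin-2-ylmethanol; the reacting (1S,6S) enantiomer is drawn | OC[C@]12O[C@H]1C=CC=C2 | intermediate
10 | dioxo osmate ester of hexavalent osmium bridging O2 and O3 of 11, chelated by the (1R,2R)-diamine (not isolated) | OC[C@]12O[C@H]1C=C[C@@H]3O[Os-2]4(=O)(=O)([N+](C)(C)[C@@H]5CCCC[C@H]5[N+]4(C)C)O[C@H]23 | intermediate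
11 | (1R,2S,3S,6S)-1-(hydroxymethyl)-7-oxabicyclo[4.1.0]hept-4-ene-2,3-diol | OC[C@]12O[C@H]1C=C[C@H](O)[C@@H]2O | intermediate
12 | benzoyl chloride | O=C(Cl)c1ccccc1 | starting material
13 | [(1R,2S,3S,6S)-3-(benzoyloxy)-2-hydroxy-7-oxabicyclo[4.1.0]hept-4-en-1-yl]methyl benzoate | O=C(OC[C@]12O[C@H]1C=C[C@H](OC(=O)c1ccccc1)[C@@H]2O)c1ccccc1 | target

## Step count and risks

Total steps: 7. Longest linear sequence: 7 steps (1 and 2 to 13).

**Step 6 (key step, proposed new method).**
- What may go wrong: osmylation may run through the oxepin tautomer, whose enol ether alkene is electron-rich and whose hydroxyl is allylic and can direct as well, leading to ring cleavage. Addition may occur at C4=C5. The diamine may discriminate too little between the two interconverting enantiomers, since cis-disubstituted ring alkenes are a poor substrate class for diamine-controlled osmylation. The chelated osmate ester may also resist sulfite at room temperature.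
- Fallback (known chemistry; the order of the two oxidations is reversed so that no arene oxide is involved): it sets out from benzoyl chloride 12, which ethanol and pyridine convert into ethyl benzoate F1. Whole-cell oxidation of F1 with recombinant Escherichia coli expressing toluene dioxygenase gives ethyl (5S,6R)-5,6-dihydroxycyclohexa-1,3-diene-1-carboxylate F2, whose carbinol centres correspond to C3 and C2 of the target in the required absolute sense. Silylation (tBuMe2SiCl, imidazole, DMF) gives ethyl (5S,6R)-5,6-bis(tert-butyldimethylsilyloxy)cyclohexa-1,3-diene-1-carboxylate F3. iBu2AlH reduces the ester to [(5S,6R)-5,6-bis(tert-butyldimethylsilyloxy)cyclohexa-1,3-dien-1-yl]methanol F4. VO(acac)2 with tert-butyl hydroperoxide epoxidises the allylic-alcohol alkene anti to the adjacent silyloxy group to give the bis-silyl ether of the epoxy triol F5. Tetrabutylammonium fluoride removes both silyl groups and the sequence rejoins the route at 11.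

**Step 5.**
- What may go wrong: premature loss of the trimethylsilyl group followed by intramolecular ether formation, incomplete second elimination, and acid-induced aromatisation or evaporative and aqueous loss of the small, polar arene oxide during isolation.
- Fallback (a lasting protecting group and an isolable, storable arene oxide): from 6, tBuMe2SiCl and imidazole give tert-butyl[(3,4-trans-dibromo-7-oxabicyclo[4.1.0]heptan-1-yl)methoxy]dimethylsilane F6. DBU in THF eliminates twice to tert-butyldimethyl[(7-oxabicyclo[4.1.0]hepta-2,4-dien-1-yl)methoxy]silane F7, which can be purified on basic alumina. Tetrabutylammonium fluoride at 0 °C releases 9 immediately before step 6.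

**Step 7.**
- What may go wrong: insufficient discrimination between the C3 and C2 hydroxyls (over-acylation or acylation at C2), acyl migration across the cis diol, and opening of the vinyl epoxide by chloride if the medium turns acidic.
- Fallback (stepwise, tin-directed): from 11, one equivalent of 12 with pyridine at −78 °C gives the primary monobenzoate [(1R,2S,3S,6S)-2,3-dihydroxy-7-oxabicyclo[4.1.0]hept-4-en-1-yl]methyl benzoate F8. Its cis diol is converted with Bu2SnO into the stannylene acetal, which 12 and Et3N acylate at the less hindered C3 oxygen, returning to 13.

**Step 2.**
- What may go wrong: dehydrogenation of the 1,4-diene to methyl benzoate by bromine, or addition to both alkenes.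
- Fallback (reduction and epoxidation before bromination, so that bromine meets a single alkene): from 3, iBu2AlH gives cyclohexa-1,4-dien-1-ylmethanol F9. VO(acac)2 with tert-butyl hydroperoxide epoxidises only the allylic-alcohol alkene to (7-oxabicyclo[4.1.0]hept-3-en-1-yl)methanol F10. Silylation gives tert-butyldimethyl[(7-oxabicyclo[4.1.0]hept-3-en-1-yl)methoxy]silane F11, and bromine adds to the remaining alkene to give F6, from which the sequence described for step 5 leads through F7 back to 9.

## Further compounds

F1 | step 6 | ethyl benzoate | CCOC(=O)c1ccccc1
F2 | step 6 | ethyl (5S,6R)-5,6-dihydroxycyclohexa-1,3-diene-1-carboxylate | CCOC(=O)C1=CC=C[C@H](O)[C@@H]1O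
F3 | step 6 | ethyl (5S,6R)-5,6-bis(tert-butyldimethylsilyloxy)cyclohexa-1,3-diene-1-carboxylate | CCOC(=O)C1=CC=C[C@H](O[Si](C)(C)C(C)(C)C)[C@@H]1O[Si](C)(C)C(C)(C)C
F4 | step 6 | [(5S,6R)-5,6-bis(tert-butyldimethylsilyloxy)cyclohexa-1,3-dien-1-yl]methanol | OCC1=CC=C[C@H](O[Si](C)(C)C(C)(C)C)[C@@H]1O[Si](C)(C)C(C)(C)C
F5 | step 6 | 2,3-bis(tert-butyldimethylsilyl) ether of triol 11 | OC[C@]12O[C@H]1C=C[C@H](O[Si](C)(C)C(C)(C)C)[C@@H]2O[Si](C)(C)C(C)(C)C
F6 | step 5 | tert-butyl[(3,4-trans-dibromo-7-oxabicyclo[4.1.0]heptan-1-yl)methoxy]dimethylsilane (racemic, both epoxide diastereomers) | CC(C)(C)[Si](C)(C)OCC12C[C@@H](Br)[C@H](Br)CC1O2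
F7 | step 5 | tert-butyldimethyl[(7-oxabicyclo[4.1.0]hepta-2,4-dien-1-yl)methoxy]silane (racemic, interconverting with its oxepin) | CC(C)(C)[Si](C)(C)OCC12OC1C=CC=C2
F8 | step 7 | [(1R,2S,3S,6S)-2,3-dihydroxy-7-oxabicyclo[4.1.0]hept-4-en-1-yl]methyl benzoate | O=C(OC[C@]12O[C@H]1C=C[C@H](O)[C@@H]2O)c1ccccc1
F9 | step 2 | cyclohexa-1,4-dien-1-ylmethanol | OCC1=CCC=CC1
F10 | step 2 | (7-oxabicyclo[4.1.0]hept-3-en-1-yl)methanol (racemic) | OCC12CC=CCC1O2
F11 | step 2 | tert-butyldimethyl[(7-oxabicyclo[4.1.0]hept-3-en-1-yl)methoxy]silane (racemic) | CC(C)(C)[Si](C)(C)OCC12CC=CCC1O2
A1 | alternative 1 | (Z)-4-benzoyloxy-2-(benzoyloxymethyl)-3-(tert-butyldimethylsilyloxy)-6-iodo-2-(triethylsilyloxy)hex-5-enal, configured as in A2 | O=C[C@@](O[Si](CC)(CC)CC)(COC(=O)c1ccccc1)[C@@H](O[Si](C)(C)C(C)(C)C)[C@@H](OC(=O)c1ccccc1)/C=C\I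
A2 | alternative 1 | cyclohexenol with the C6 hydroxyl trans to the C1 triethylsilyloxy group | O=C(OC[C@]1(O[Si](CC)(CC)CC)[C@H](O)C=C[C@H](OC(=O)c2ccccc2)[C@@H]1O[Si](C)(C)C(C)(C)C)c1ccccc1
A3 | alternative 2 | furfuryl benzoate | O=C(OCc1ccco1)c1ccccc1
A4 | alternative 2 | vinylene carbonate | O=C1OC=CO1
A5 | alternative 2 | endo 7-oxanorbornene carbonate | O=C(OC[C@]12O[C@H](C=C1)[C@@H]1OC(=O)O[C@@H]12)c1ccccc1
A6 | alternative 3 | six-membered lactone with a 2-(tert-butyldimethylsilyloxy) group (either configuration), a 3,4-acetonide and a 5-[(E)-2-chlorovinyl] group trans to the acetonide | O=C1O[C@@H](/C=C/Cl)[C@@H]2OC(C)(C)O[C@@H]2C1O[Si](C)(C)C(C)(C)C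
A7 | alternative 3 | cyclohexene alpha-silyloxy acid with the C6 chloride trans to the C1 oxygen | OC(=O)[C@]1(O[Si](C)(C)C(C)(C)C)[C@H](Cl)C=C[C@@H]2OC(C)(C)O[C@H]12
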